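I took each exchange on the complex to take up one incoming ligand and free one leaving ligand, so I began from the charge of incoming ligand as a fixed budget.

| setting | beta | red | ochre | amber |
|---|---|---|---|---|
| starting complex | 12 mM | 12 mM | 12 mM | 12 mM |
| incoming ligand | 1 equiv | 1.00 equiv | 1.00 equiv | 1.00 equiv |
| scavenger | 3.5 equiv | 1.00 equiv | 1.50 equiv | 2.20 equiv |
| remark | run made earlier |  |  |  |
| time |  | 3.0 min | 3.0 min | 3.0 min |

beta run (percent of the starting complex charged)

| time / s | starting complex / % | complex with three exchanged / % |
|---|---|---|
| 10.0 | 55.6 | 0.8 |
| 15.0 | 45.5 | 1.6 |
| 25.0 | 36.1 | 0.8 |
| 40.0 | 31.4 | 1.2 |
| 50.0 | 28.7 | 1.4 |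
| 80.0 | 27.2 | 2.0 |
| 90.0 | 28.3 | 2.4 |

(standard deviation of a reading: 0.5 percentage points)

* part of the starting complex that has reacted at the end, red
* part of the starting complex that has reacted at the end, ochre
* part of the starting complex that has reacted at the end, amber
* what raising the equivalents of scavenger from its lowest to its highest value here does to the part of the starting complex that has reacted (changes below 5 percentage points count as none) (no change / it falls / it rises)

I assumed that the loss of starting complex was first order in incoming ligand, the one concentration I took to set its rate. As a rough working rule, not a consequence of that order, I let the logarithm of the starting complex left at the plateau fall in proportion to the incoming ligand charged, however long the run took to get there. In the beta run the starting complex had levelled off by 50.0 s, and its readings from then on average: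

left at the plateau = 28.1%

I treated incoming ligand as the limiting reagent, so that one charge of it had bought this plateau. That gave me the decay per charge, the natural logarithm of charged over left:

decay per charge = 1.27

Red, ochre and amber hold the same 1.00 equiv of incoming ligand, and their 3.0 min is longer than beta took to level off, so:

reacted = 71.9%

The weak link was the scavenger, which no earlier run changes. Beta had 3.5 equiv, but red has 1.00 equiv, which only matches the incoming ligand. If one scavenger takes up one leaving ligand, that charge still covers what the budget can free, so I kept the same figure for the three flasks and expected no change, with red the least sure.

The forecast gave 68%, 71% and 72% for red, ochre and amber, with no change as its trend, and said “This scavenger dependence is a guess”; its red stood below my figure.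

The flasks gave 73.6%, 72.1% and 72.0%, a change of −1.7 percentage points from red to amber, which counts as no change.

    leaving ligand + incoming ligand ⇌ idle adduct, settled at all times (K = 130 M⁻¹)
    complex with two exchanged + incoming ligand → leaving ligand + complex with three exchanged (k = 12.7 M⁻¹ s⁻¹)
    complex with three exchanged + incoming ligand ⇌ leaving ligand + complex with four exchanged (K = 0.600, k = 44.2 M⁻¹ s⁻¹)
    complex with one exchanged + incoming ligand → leaving ligand + complex with two exchanged (k = 2.38 M⁻¹ s⁻¹)
    starting complex + incoming ligand → leaving ligand + complex with one exchanged (k = 7.51 M⁻¹ s⁻¹)
    scavenger + leaving ligand → scavenged by-product (k = 87.6 M⁻¹ s⁻¹)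

Amber's result, put the same way, is a decay per charge of 1.27. I carried the 1.27 read from the beta readings to a neighbouring flask, which is amber with 1.70 equiv of incoming ligand. Scaling the decay by that charge gives 88.5% reacted. The neighbouring flask reached 90.6%, with 9.39% of its starting complex left.

Readings and results were computed for an exercise; scatter was added.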